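The target is an achiral diaryl ether. Both CH2OH groups are traced back to methyl esters, the C5 and C5′ bromines to phenol-directed bromination, and 4-OH and 4′-OH to methyl ethers.
The plan rests on the unbroken sequence on ring B: C1′ (carbon substituent), C2′ (O–ring A), C3′ (OH), C4′ (OH). C1′ and C2′ are the two carbons of an ynoate, C3′ and C4′ are C2 and C3 of a 3-oxygenated furan, and the 3′-OH oxygen is the furan oxygen.
The key disconnection is C2′–C3′ plus C1′–C6′, by [4+2] cycloaddition of 3-methoxyfuran to the ring A aryloxypropiolate and opening of the oxygen bridge. The aryl–O–C2′ bond is made earlier on acyclic carbon, by oxa-Michael addition to methyl propiolate followed by bromination and two dehydrobrominations.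
Ring order: ring A is bought as isovanillin and its C2 bromine is set first. Ring B is formed last from non-aromatic parts.

Key step: step 8

Remark: the target has no stereocentre. The two transient chiral intermediates (the vicinal dibromide and the oxanorbornadiene) are racemates whose stereocentres are erased in the step that forms them.

Step 1
Reactants: 1 isovanillin (3-hydroxy-4-methoxybenzaldehyde)
Product: 2 2-bromoisovanillin (2-bromo-3-hydroxy-4-methoxybenzaldehyde)
Conditions: Br2 (1.05 equiv), NaOAc (2 equiv), Fe powder (cat.), AcOH, rt
Reagents that add atoms: bromine, BrBr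
Why: Electrophilic aromatic bromination directed by the free phenol, which under these buffered conditions is established to enter isovanillin at C2, the ortho position between OH and CHO, rather than at C6.

Step 2
Reactants: 2 2-bromoisovanillin
Product: 3 2-bromo-3-hydroxy-4-methoxybenzoic acid
Conditions: NaClO2 (1.5 equiv), NaH2PO4 (2 equiv), 2-methyl-2-butene (10 equiv), t-BuOH–H2O, 0 °C → rt
Reagents that add atoms: sodium chlorite, [Na+].[O-]Cl=O
Why: Pinnick oxidation takes the aldehyde to the acid through its chlorous acid adduct, and the large excess of alkene removes HOCl before it can chlorinate the phenol ring.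

Step 3
Reactants: 3 2-bromo-3-hydroxy-4-methoxybenzoic acid
Product: 4 methyl 2-bromo-3-hydroxy-4-methoxybenzoate
Conditions: MeOH, H2SO4 (cat.), reflux
Reagents that add atoms: methanol, CO
Why: Fischer esterification, which still proceeds on a benzoic acid with a single ortho substituent and leaves the phenol, the aryl bromide and the methyl ether untouched.

Step 4
Reactants: 4 methyl 2-bromo-3-hydroxy-4-methoxybenzoate; 5 methyl propiolate
Product: 6 methyl 2-bromo-4-methoxy-3-{[(1E)-3-methoxy-3-oxoprop-1-en-1-yl]oxy}benzoate
Conditions: DABCO (10 mol %), CH2Cl2, 0 °C → rt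
Reagents that add atoms: none
Why: Amine-catalysed oxa-Michael addition of a phenol to a propiolate, in which DABCO adds to 5, the zwitterion deprotonates 4 and the phenoxide displaces the ammonium group by addition–elimination to give the favoured E enol ether.

Step 5
Reactants: 6 methyl 2-bromo-4-methoxy-3-{[(1E)-3-methoxy-3-oxoprop-1-en-1-yl]oxy}benzoate
Product: 8 methyl 2-bromo-3-{[(1Z)-2-bromo-3-methoxy-3-oxoprop-1-en-1-yl]oxy}-4-methoxybenzoate, via vicinal dibromide 7 (not isolated)
Conditions: Br2 (1.05 equiv), CH2Cl2, 0 °C; then Et3N (1.5 equiv), 0 °C → rt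
Reagents that add atoms: bromine, BrBr
Why: Bromine addition to the enol ether double bond outruns substitution of the ester- and bromine-deactivated ring A, and the amine then removes the acidic α-proton together with the ionisable bromide on the oxygen-bearing carbon, which, as in the known bromination–dehydrobromination of 3-alkoxyacrylates, settles on the Z alkene with OAr trans to the ester and the remaining vinyl hydrogen anti to bromine.

Step 6
Reactants: 8 methyl 2-bromo-3-{[(1Z)-2-bromo-3-methoxy-3-oxoprop-1-en-1-yl]oxy}-4-methoxybenzoate
Product: 9 methyl 2-bromo-4-methoxy-3-[(3-methoxy-3-oxoprop-1-yn-1-yl)oxy]benzoate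
Conditions: LiN(SiMe3)2 (1.1 equiv), THF, −78 → −40 °C; cold pH 7 buffer; short pad of neutral Al2O3, used at once
Reagents that add atoms: none
Why: Base-induced anti dehydrobromination, the classical closing step of ynol ether syntheses from 2-bromovinyl ethers and of alkynoate syntheses from 2-bromoalk-2-enoates, is favoured here because the vinyl hydrogen is anti-periplanar to bromine, acidified by OAr and placed next to the lithium-binding ester carbonyl, while the hindered amide spares both esters, the aryl bromide and the electrophilic product.

Step 7
Reactants: 10 3-bromofuran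
Product: 11 3-methoxyfuran
Conditions: NaOMe (3 equiv), CuI (10 mol %), MeOH–NMP, 110 °C, sealed vessel; distillation
Reagents that add atoms: sodium methoxide, C[O-].[Na+]
Why: Ullmann-type copper-catalysed methoxylation of a heteroaryl bromide, the standard entry to 3-methoxy five-membered heteroarenes, with the volatile product separated by distillation.

Step 8
Reactants: 9 methyl 2-bromo-4-methoxy-3-[(3-methoxy-3-oxoprop-1-yn-1-yl)oxy]benzoate; 11 3-methoxyfuran
Product: 13 methyl 2-[2-bromo-6-methoxy-3-(methoxycarbonyl)phenoxy]-3-hydroxy-4-methoxybenzoate, via 7-oxanorbornadiene cycloadduct 12 (not isolated)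
Conditions: 11 (4 equiv), PhMe (1 M), 4 Å MS, 80 °C, sealed tube; evaporate; CSA (10 mol %), CH2Cl2, rt
Reagents that add atoms: none
Why: Proposed new method: the HOMO of 11 is largest at furan C2 (β-carbon of the enol ether and α to the ring oxygen) and the LUMO of 9 is largest at the aryloxy-bearing alkyne carbon (β to the ester), so a normal-demand, strongly asynchronous intermolecular [4+2] cycloaddition should join furan C2 to that carbon (C3′–C2′) and furan C5 to the ester-bearing carbon (C6′–C1′), closing the six-membered carbocycle of ring B as the oxygen-bridged diene 12. The closest known reaction type is the Diels–Alder addition of 3-alkoxyfurans to acetylenic esters (acetylenedicarboxylates, propiolates, 3-halopropiolates) with acid opening of the adduct to a catechol monoether, and what has not been shown is a β-aryloxy push–pull ynoate as the 2π partner, whose donor raises the LUMO, hence the very electron-rich furan in excess, the high concentration and the heating. Protonation of the bridge oxygen then breaks its bond to the former furan C5, because only this cleavage leaves a pentadienyl cation whose charge-bearing positions C4′ and C2′ carry OMe and OAr, whereas cleavage at the former furan C2 would put charge on the ester-bearing carbon, and loss of the C3′ proton gives the phenol with the bridge oxygen retained as 3′-OH. This aromatisation is irreversible and drains the reversible cycloaddition. The two bridgehead stereocentres of 12 arise as a racemate, are tied to each other by the bicycle and vanish in 13, so no stereocontrol is required. The selectivities needed are the orientation of addition and the direction of bridge opening, both set by the 3-methoxy group and reinforced by the aryloxy donor; benzofuran-type cyclisation of the ynol ether is blocked by the Br and OMe groups at both ortho positions of ring A, and proton loss from a zwitterion to a 2-vinylated furan is disfavoured by the non-polar, acid-free medium of the first stage.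

Step 9
Reactants: 13 methyl 2-[2-bromo-6-methoxy-3-(methoxycarbonyl)phenoxy]-3-hydroxy-4-methoxybenzoate
Product: 14 methyl 2-[2-bromo-6-hydroxy-3-(methoxycarbonyl)phenoxy]-3,4-dihydroxybenzoate
Conditions: BBr3 (6 equiv), CH2Cl2, −78 → 0 °C; ice-water
Reagents that add atoms: none
Why: Lewis acid ether cleavage, in which BBr3 binds each aryl methyl ether oxygen and bromide removes the methyl group by SN2, cannot break the diaryl ether and spares methyl benzoates at or below 0 °C, and since every later step is acidic or runs on aluminium phenoxides in the cold, neither Smiles migration of ring B to the new 4-OH nor lactonisation onto the C1′ ester is invited.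

Step 10
Reactants: 14 methyl 2-[2-bromo-6-hydroxy-3-(methoxycarbonyl)phenoxy]-3,4-dihydroxybenzoate
Product: 15 methyl 5-bromo-2-[2,5-dibromo-6-hydroxy-3-(methoxycarbonyl)phenoxy]-3,4-dihydroxybenzoate
Conditions: Br2 (2.1 equiv), AcOH, rt
Reagents that add atoms: bromine, BrBr
Why: Phenol-controlled electrophilic aromatic bromination, in which C5 is the only free position ortho or para to 4-OH in ring A, and in ring B C5′ is ortho to 4′-OH, para to the aryloxy group and meta to the ester whereas C6′ is served only by 3′-OH and lies ortho to the ester, the same preference as in the known 5-bromination of 3,4-dihydroxybenzoates.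

Step 11
Reactants: 15 methyl 5-bromo-2-[2,5-dibromo-6-hydroxy-3-(methoxycarbonyl)phenoxy]-3,4-dihydroxybenzoate
Product: 16 6-bromo-3-[2,5-dibromo-6-hydroxy-3-(hydroxymethyl)phenoxy]-4-(hydroxymethyl)benzene-1,2-diol (CNP0104332.0)
Conditions: i-Bu2AlH (10 equiv), THF, −78 → 0 °C; aq. potassium sodium tartrate
Reagents that add atoms: none
Why: Hydride reduction of esters with i-Bu2AlH, in which three equivalents are consumed by the phenols to form aluminium phenoxides that mask them, and the excess takes both esters to primary alcohols without touching the aryl bromides or the diaryl ether.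

Compound list
1 | isovanillin (3-hydroxy-4-methoxybenzaldehyde) | COc1ccc(C=O)cc1O | starting material
2 | 2-bromo-3-hydroxy-4-methoxybenzaldehyde | COc1ccc(C=O)c(Br)c1O | intermediate
3 | 2-bromo-3-hydroxy-4-methoxybenzoic acid | COc1ccc(C(=O)O)c(Br)c1O | intermediate
4 | methyl 2-bromo-3-hydroxy-4-methoxybenzoate | COC(=O)c1ccc(OC)c(O)c1Br | intermediate
5 | methyl propiolate | C#CC(=O)OC | starting material
6 | methyl 2-bromo-4-methoxy-3-{[(1E)-3-methoxy-3-oxoprop-1-en-1-yl]oxy}benzoate | COC(=O)/C=C/Oc1c(Br)c(C(=O)OC)ccc1OC | intermediate
7 | methyl 2-bromo-3-{[(1R*,2R*)-1,2-dibromo-3-methoxy-3-oxopropyl]oxy}-4-methoxybenzoate (racemic, anti adduct drawn) | COC(=O)[C@H](Br)[C@H](Br)Oc1c(Br)c(C(=O)OC)ccc1OC | intermediate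
8 | methyl 2-bromo-3-{[(1Z)-2-bromo-3-methoxy-3-oxoprop-1-en-1-yl]oxy}-4-methoxybenzoate | COC(=O)/C(Br)=C/Oc1c(Br)c(C(=O)OC)ccc1OC | intermediate
9 | methyl 2-bromo-4-methoxy-3-[(3-methoxy-3-oxoprop-1-yn-1-yl)oxy]benzoate | COC(=O)C#COc1c(Br)c(C(=O)OC)ccc1OC | intermediate
10 | 3-bromofuran | Brc1ccoc1 | starting material
11 | 3-methoxyfuran | COc1ccoc1 | intermediate
12 | methyl 3-[2-bromo-6-methoxy-3-(methoxycarbonyl)phenoxy]-5-methoxy-7-oxabicyclo[2.2.1]hepta-2,5-diene-2-carboxylate (racemic, one enantiomer drawn) | COC1=C[C@@H]2O[C@H]1C(Oc3c(Br)c(C(=O)OC)ccc3OC)=C2C(=O)OC | intermediate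
13 | methyl 2-[2-bromo-6-methoxy-3-(methoxycarbonyl)phenoxy]-3-hydroxy-4-methoxybenzoate | COC(=O)c1ccc(OC)c(O)c1Oc1c(Br)c(C(=O)OC)ccc1OC | intermediate
14 | methyl 2-[2-bromo-6-hydroxy-3-(methoxycarbonyl)phenoxy]-3,4-dihydroxybenzoate | COC(=O)c1ccc(O)c(O)c1Oc1c(Br)c(C(=O)OC)ccc1O | intermediate
15 | methyl 5-bromo-2-[2,5-dibromo-6-hydroxy-3-(methoxycarbonyl)phenoxy]-3,4-dihydroxybenzoate | COC(=O)c1cc(Br)c(O)c(O)c1Oc1c(Br)c(C(=O)OC)cc(Br)c1O | intermediate
16 | 6-bromo-3-[2,5-dibromo-6-hydroxy-3-(hydroxymethyl)phenoxy]-4-(hydroxymethyl)benzene-1,2-diol | OCc1cc(Br)c(O)c(Oc2c(CO)cc(Br)c(O)c2O)c1Br | target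

Total step count: 11. Longest linear sequence: 10 (steps 1–6 and 8–11); step 7 is a one-step side branch.

Steps most likely to fail

Step 8. The aryloxy donor may lower the electrophilicity of the alkyne so far that the cycloaddition is overtaken by thermal decay of the furan or by hydration of the ynol ether. The polar pathway may also stop at conjugate substitution at furan C2 without ring closure. The fallback gives up the benzannulation and makes the diaryl ether by nucleophilic aromatic substitution; it sets out from 4 and comes back at 14. Phenol 4 and commercial 2-fluoro-3,4-dimethoxybenzaldehyde (K2CO3, DMF, 110 °C, fluoride activated by the ortho formyl group) should give methyl 2-bromo-3-(6-formyl-2,3-dimethoxyphenoxy)-4-methoxybenzoate F1. Pinnick oxidation would give 2-[2-bromo-6-methoxy-3-(methoxycarbonyl)phenoxy]-3,4-dimethoxybenzoic acid F2. Fischer esterification would then give methyl 2-[2-bromo-6-methoxy-3-(methoxycarbonyl)phenoxy]-3,4-dimethoxybenzoate F3. BBr3 under the conditions of step 9 cleaves all three methyl ethers of F3 and delivers 14.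

Step 6. The base may displace the aryloxide by addition–elimination, the elimination may stall, or the freshly formed ynol ether may be consumed by nucleophiles or moisture during isolation. The fallback avoids the ynol ether by reversing the order of ring formation and ether formation; it sets out from 5, 11 and 4 and comes back at 13 through 12. Terminal bromination of 5 (N-bromosuccinimide, AgNO3 cat., acetone) gives methyl 3-bromopropiolate F4, an established furan dienophile. With 11 (PhMe, rt → 40 °C) F4 should give, with the same orientation, racemic methyl 3-bromo-5-methoxy-7-oxabicyclo[2.2.1]hepta-2,5-diene-2-carboxylate F5. Without isolation of F5, the caesium salt of 4 (Cs2CO3, MeCN, 0 °C → rt) would replace the vinylic bromide by conjugate addition–elimination, as alkoxides are known to do on such adducts. This furnishes 12, which is opened with catalytic acid to 13.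

Step 11. The esters are deactivated by the para aluminium phenoxides and may be reduced incompletely. The catechol may stay bound to aluminium at work-up, and the p-hydroxybenzylic alcohols may ionise to quinone methides during an acidic release. The fallback masks the phenols first; it sets out from 15 and comes back at 16. Silylation (t-BuMe2SiOTf, 2,6-lutidine, CH2Cl2) should give the tris(tert-butyldimethylsilyl) ether of 15 F6. Reduction with i-Bu2AlH (5 equiv, CH2Cl2, −78 °C) would give the tris(tert-butyldimethylsilyl) ether of 16 F7. Buffered fluoride (Bu4NF, AcOH, THF, 0 °C) then releases 16 under near-neutral conditions.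

Further compounds
F1 | step 8 | methyl 2-bromo-3-(6-formyl-2,3-dimethoxyphenoxy)-4-methoxybenzoate | O=Cc1ccc(OC)c(OC)c1Oc1c(Br)c(C(=O)OC)ccc1OC
F2 | step 8 | 2-[2-bromo-6-methoxy-3-(methoxycarbonyl)phenoxy]-3,4-dimethoxybenzoic acid | OC(=O)c1ccc(OC)c(OC)c1Oc1c(Br)c(C(=O)OC)ccc1OC
F3 | step 8 | methyl 2-[2-bromo-6-methoxy-3-(methoxycarbonyl)phenoxy]-3,4-dimethoxybenzoate | COC(=O)c1ccc(OC)c(OC)c1Oc1c(Br)c(C(=O)OC)ccc1OC
F4 | step 6 | methyl 3-bromopropiolate | COC(=O)C#CBr
F5 | step 6 | methyl 3-bromo-5-methoxy-7-oxabicyclo[2.2.1]hepta-2,5-diene-2-carboxylate (racemic, one enantiomer drawn) | COC1=C[C@@H]2O[C@H]1C(Br)=C2C(=O)OC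
F6 | step 11 | tris(tert-butyldimethylsilyl) ether of 15 | COC(=O)c1cc(Br)c(O[Si](C)(C)C(C)(C)C)c(O[Si](C)(C)C(C)(C)C)c1Oc1c(Br)c(C(=O)OC)cc(Br)c1O[Si](C)(C)C(C)(C)C
F7 | step 11 | tris(tert-butyldimethylsilyl) ether of 16 | OCc1cc(Br)c(O[Si](C)(C)C(C)(C)C)c(O[Si](C)(C)C(C)(C)C)c1Oc1c(Br)c(CO)cc(Br)c1O[Si](C)(C)C(C)(C)C
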